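**Plan**
- Retrosynthesis first cuts the 4'-O–CH2 bond of the prenyl ether. It then cuts C5'–CMe2 as a retro aromatic Claisen of a 4'-O-prenyl ether. This leaves a (3R)-7,2',4'-trioxygenated isoflavan.
- Next, both ring bonds of C3 (C2–C3 and C3–C4) are cut. C3 is the only atom of the pyran ring that carries ring B. It lies between C2 (bound to O1) and C4 (bound to C4a), so removing it leaves O1–C2=C4–C4a–C8a. That is the furan ring of a 6-oxygenated benzofuran, and the other fragment is an aryl(chloro)carbene.
- Forward, ring A with its furan ring is bought as benzofuran-6-ol. Ring B is bought as 4-(benzyloxy)salicylaldehyde and converted into a chlorodiazirine. Carbene insertion joins the two halves and expands the furan (5) to a pyrylium ring (6), and hydride then gives the isoflav-3-ene.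
- The single stereocentre C3 comes from an Ir-catalysed asymmetric hydrogenation of C3=C4. This is run before any prenyl alkene is present, and no later step touches C3.
- The end game is debenzylation at 4'-O, O-prenylation, Claisen shift to C5', a second O-prenylation, and removal of the two MOM groups.

Key step: step 6

Assumption: the (4S,5S) antipode of the phosphinite–oxazoline iridium catalyst is taken to deliver the 3R series by analogy with simpler 3-aryl-2H-chromenes; if the sense proves opposite, the mirror-image catalyst is used.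

Step 1
Reactants: 1 benzofuran-6-ol
Product: 2 6-(methoxymethoxy)benzofuran
Conditions: MOMCl, i-Pr2NEt, CH2Cl2, 0 °C to rt
Reagents that add atoms: chloromethyl methyl ether, COCCl
Why: Williamson-type O-alkylation of the phenol with the reactive α-chloro ether should give an acetal ether that keeps the oxygen a donor and withstands carbene, hydride, hydrogenation, base and 200 °C.

Step 2
Reactants: 3 4-(benzyloxy)-2-hydroxybenzaldehyde
Product: 4 4-(benzyloxy)-2-(methoxymethoxy)benzaldehyde
Conditions: MOMCl, i-Pr2NEt, CH2Cl2, 0 °C to reflux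
Reagents that add atoms: chloromethyl methyl ether, COCCl
Why: Williamson-type O-alkylation of the chelated phenol; MOM is chosen because, unlike an acyl, sulfonyl or silyl group, it cannot migrate to the neighbouring amidine nitrogen in steps 4 and 5.

Step 3
Reactants: 4 4-(benzyloxy)-2-(methoxymethoxy)benzaldehyde
Product: 5 4-(benzyloxy)-2-(methoxymethoxy)benzonitrile
Conditions: I2, 28% aq NH3, THF, rt
Reagents that add atoms: ammonia, N
Why: Oxidative ammonolysis of an aldehyde, in which the aldimine is N-iodinated and loses HI to give the nitrile, is well precedented for alkoxybenzaldehydes and leaves acetal and benzyl ethers alone.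

Step 4
Reactants: 5 4-(benzyloxy)-2-(methoxymethoxy)benzonitrile
Product: 7 4-(benzyloxy)-2-(methoxymethoxy)benzamidine hydrochloride, via lithium bis(trimethylsilyl)amidinate 6 (not isolated)
Conditions: LiHMDS, THF, 0 °C to rt; then HCl in EtOH (no excess), 0 °C
Reagents that add atoms: lithium hexamethyldisilazide, [Li]N([Si](C)(C)C)[Si](C)(C)C; hydrogen chloride, Cl
Why: Addition of the silylamide to the nitrile followed by ethanolysis of the N–Si bonds is the standard nitrile-to-amidine conversion, and the strongly basic amidine consumes the acid so that the MOM group should survive.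

Step 5
Reactants: 7 4-(benzyloxy)-2-(methoxymethoxy)benzamidine hydrochloride
Product: 8 3-[4-(benzyloxy)-2-(methoxymethoxy)phenyl]-3-chloro-3H-diazirine
Conditions: aq NaOCl, LiCl, DMSO/pentane, 0 °C to rt; kept cold as a solution and used at once
Reagents that add atoms: sodium hypochlorite, [Na+].[O-]Cl; lithium chloride (chloride pool), [Li+].[Cl-]
Why: Graham oxidation (double N-chlorination, base-induced N–N closure and return of chloride to carbon) is known for 4-alkoxybenzamidines, and the electron-poor N-chloroamidine group should slow ring chlorination.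

Step 6
Reactants: 2 6-(methoxymethoxy)benzofuran; 8 3-[4-(benzyloxy)-2-(methoxymethoxy)phenyl]-3-chloro-3H-diazirine
Product: 12 3-[4-(benzyloxy)-2-(methoxymethoxy)phenyl]-7-(methoxymethoxy)-2H-chromene, via arylchlorocarbene 9 (not isolated), via chlorocyclopropane 10 (not isolated), via isoflavylium chloride 11 (not isolated)
Conditions: 2 (3 equiv, about 1 M), 4 Å MS, MeCN, 45 °C, slow addition of 8; then NaBH4, THF, −20 to 0 °C; excess 2 recovered
Reagents that add atoms: none
Why: Proposed new method: loss of N2 from 8 gives the singlet arylchlorocarbene 9, which adds in a concerted [2+1] cheletropic manner to the C2=C3 enol-ether bond of 2, the only non-benzenoid π bond present and one made more nucleophilic by O1 and by the 6-OMOM group para to C3a, and this closes the three-membered ring of 10. In 10 chloride leaves while the C1a–C6b bond shared by the three- and five-membered rings opens (disrotatory 2π cyclopropyl-to-allyl cation opening, pushed by the ring-oxygen lone pair), so the six-membered ring is not closed by a cyclisation but arises from the furan ring by ring expansion, with the carbene carbon becoming C3 that carries ring B and aromatisation to the pyrylium ring of 11 as the driving force. The closest known reaction types are the Ciamician–Dennstedt-type one-carbon insertion of arylchlorodiazirines into pyrroles and indoles and the ring expansion of dihalocarbene adducts of benzofurans to 3-halo-2H-chromenes, and the untested part is the arylchlorocarbene variant on a benzofuran that ends in an isoflavylium salt. The three stereocentres of 10 are erased on opening, both C1 epimers should converge because the 2,4-dioxygenated aryl group allows stepwise ionisation of the epimer whose chloride is badly placed for the concerted opening, and 12 is achiral. The step needs 9 to choose 2 over azine formation and over 1,5 C–H insertion into its own OCH2O group, which is served by slow addition of 8 to an excess of concentrated 2 and by the conjugation of the empty carbene orbital with the donor arene, which has to be broken for insertion. It also needs hydride attack at C2 and not at C4 of 11, which is favoured because C2 lies next to the charged oxygen, C4 is relieved by the 7-OMOM donor, and attack at C2 gives the stilbene-conjugated 2H-chromene.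

Step 7
Reactants: 12 3-[4-(benzyloxy)-2-(methoxymethoxy)phenyl]-7-(methoxymethoxy)-2H-chromene
Product: 13 (3R)-3-[4-(benzyloxy)-2-(methoxymethoxy)phenyl]-7-(methoxymethoxy)chroman
Conditions: H2 (50 bar), [Ir(cod)((4S,5S)-ThrePHOX)]BArF (1–2 mol %), CH2Cl2, rt
Reagents that add atoms: none
Why: Iridium N,P-ligand catalysed asymmetric hydrogenation of an unfunctionalised trisubstituted olefin, closely precedented on MOM-protected 3-aryl-2H-chromenes, should add H2 to C3=C4 from the face left open by the chiral phosphinite–oxazoline pocket and so set C3 as R, at a stage where no prenyl alkene is present and with the benzyl ether left intact.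

Step 8
Reactants: 13 (3R)-3-[4-(benzyloxy)-2-(methoxymethoxy)phenyl]-7-(methoxymethoxy)chroman
Product: 14 3-(methoxymethoxy)-4-[(3R)-7-(methoxymethoxy)chroman-3-yl]phenol
Conditions: H2 (1 atm), 10% Pd/C, EtOAc/EtOH, rt
Reagents that add atoms: none
Why: Catalytic hydrogenolysis cleaves only the O-benzyl bond and frees the 4'-OH alone, because the MOM ethers, the chroman C–O bond and C3 are inert under neutral conditions.

Step 9
Reactants: 14 3-(methoxymethoxy)-4-[(3R)-7-(methoxymethoxy)chroman-3-yl]phenol
Product: 15 (3R)-7-(methoxymethoxy)-3-[2-(methoxymethoxy)-4-(3-methylbut-2-enyloxy)phenyl]chroman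
Conditions: prenyl bromide, K2CO3, acetone, reflux
Reagents that add atoms: 1-bromo-3-methylbut-2-ene, CC(C)=CCBr
Why: Williamson ether synthesis on the only free phenol should proceed by SN2 attack at the primary allylic carbon.

Step 10
Reactants: 15 (3R)-7-(methoxymethoxy)-3-[2-(methoxymethoxy)-4-(3-methylbut-2-enyloxy)phenyl]chroman
Product: 17 5-(methoxymethoxy)-4-[(3R)-7-(methoxymethoxy)chroman-3-yl]-2-(2-methylbut-3-en-2-yl)phenol, via ortho-dienone 16 (not isolated)
Conditions: PhNEt2, 200 °C (sealed tube or microwave), Ar
Reagents that add atoms: none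
Why: Aromatic Claisen rearrangement, in which the [3,3] shift joins the CMe2 terminus of the prenyl group to C5' with allyl inversion, C5' being preferred to C3' because C3' is wedged between the 2'-OMOM and 4'-O groups and would have to accept a quaternary carbon, after which dienone 16 enolises, the para position C1' is blocked, the basic solvent holds back acid-induced cyclisation, and C3 is remote and untouched.

Step 11
Reactants: 17 5-(methoxymethoxy)-4-[(3R)-7-(methoxymethoxy)chroman-3-yl]-2-(2-methylbut-3-en-2-yl)phenol
Product: 18 (3R)-7-(methoxymethoxy)-3-[2-(methoxymethoxy)-5-(2-methylbut-3-en-2-yl)-4-(3-methylbut-2-enyloxy)phenyl]chroman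
Conditions: prenyl bromide, K2CO3, DMF, rt to 40 °C
Reagents that add atoms: 1-bromo-3-methylbut-2-ene, CC(C)=CCBr
Why: Williamson ether synthesis, which works on phenols flanked by one tert-alkyl group when a polar aprotic solvent and an unhindered allylic bromide are used.

Step 12
Reactants: 18 (3R)-7-(methoxymethoxy)-3-[2-(methoxymethoxy)-5-(2-methylbut-3-en-2-yl)-4-(3-methylbut-2-enyloxy)phenyl]chroman
Product: 20 manuifolin D, via bis(trimethylsilyl) ether 19 (not isolated)
Conditions: TMSOTf, 2,2'-bipyridyl, MeCN, 0 °C to rt; then H2O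
Reagents that add atoms: trimethylsilyl trifluoromethanesulfonate, C[Si](C)(C)OS(=O)(=O)C(F)(F)F (its silicon stays only in 19; only hydrogen stays in 20)
Why: The silyl triflate/bipyridyl cleavage of aryl MOM ethers turns the acetal into an aryl silyl ether and a pyridinium salt without free Brønsted acid, and water then hydrolyses both, so the acid-labile aryl prenyl ether and the two alkenes should survive.

**Compound list**
1 | benzofuran-6-ol | Oc1ccc2ccoc2c1 | starting material
2 | 6-(methoxymethoxy)benzofuran | COCOc1ccc2ccoc2c1 | intermediate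
3 | 4-(benzyloxy)-2-hydroxybenzaldehyde | Oc1cc(OCc2ccccc2)ccc1C=O | starting material
4 | 4-(benzyloxy)-2-(methoxymethoxy)benzaldehyde | COCOc1cc(OCc2ccccc2)ccc1C=O | intermediate
5 | 4-(benzyloxy)-2-(methoxymethoxy)benzonitrile | COCOc1cc(OCc2ccccc2)ccc1C#N | intermediate
6 | lithium N,N'-bis(trimethylsilyl)-4-(benzyloxy)-2-(methoxymethoxy)benzamidinate (not isolated) | COCOc1cc(OCc2ccccc2)ccc1C(=N[Si](C)(C)C)N([Li])[Si](C)(C)C | intermediate
7 | 4-(benzyloxy)-2-(methoxymethoxy)benzamidine hydrochloride | COCOc1cc(OCc2ccccc2)ccc1C(N)=N.Cl | intermediate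
8 | 3-[4-(benzyloxy)-2-(methoxymethoxy)phenyl]-3-chloro-3H-diazirine | COCOc1cc(OCc2ccccc2)ccc1C1(Cl)N=N1 | intermediate
9 | [4-(benzyloxy)-2-(methoxymethoxy)phenyl]chlorocarbene (not isolated) | COCOc1cc(OCc2ccccc2)ccc1[C]Cl | intermediate
10 | 1-[4-(benzyloxy)-2-(methoxymethoxy)phenyl]-1-chloro-4-(methoxymethoxy)-1a,6b-dihydro-1H-cyclopropa[b]benzofuran, racemic, both C1 epimers (not isolated) | COCOc1ccc2c(c1)OC1C2C1(Cl)c1ccc(OCc2ccccc2)cc1OCOC | intermediate
11 | 3-[4-(benzyloxy)-2-(methoxymethoxy)phenyl]-7-(methoxymethoxy)chromenylium chloride, an isoflavylium salt (not isolated) | COCOc1ccc2cc(-c3ccc(OCc4ccccc4)cc3OCOC)c[o+]c2c1.[Cl-] | intermediate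
12 | 3-[4-(benzyloxy)-2-(methoxymethoxy)phenyl]-7-(methoxymethoxy)-2H-chromene, an isoflav-3-ene | COCOc1ccc2c(c1)OCC(=C2)c1ccc(OCc3ccccc3)cc1OCOC | intermediate
13 | (3R)-3-[4-(benzyloxy)-2-(methoxymethoxy)phenyl]-7-(methoxymethoxy)chroman | COCOc1cc(OCc2ccccc2)ccc1[C@@H]1COc2cc(OCOC)ccc2C1 | intermediate
14 | 3-(methoxymethoxy)-4-[(3R)-7-(methoxymethoxy)chroman-3-yl]phenol | COCOc1cc(O)ccc1[C@@H]1COc2cc(OCOC)ccc2C1 | intermediate
15 | (3R)-7-(methoxymethoxy)-3-[2-(methoxymethoxy)-4-(3-methylbut-2-enyloxy)phenyl]chroman | COCOc1cc(OCC=C(C)C)ccc1[C@@H]1COc2cc(OCOC)ccc2C1 | intermediate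
16 | 3-(methoxymethoxy)-4-[(3R)-7-(methoxymethoxy)chroman-3-yl]-6-(2-methylbut-3-en-2-yl)cyclohexa-2,4-dien-1-one, both C6 epimers (not isolated) | O=C1C=C(OCOC)C([C@@H]2COc3cc(OCOC)ccc3C2)=CC1C(C)(C)C=C | intermediate
17 | 5-(methoxymethoxy)-4-[(3R)-7-(methoxymethoxy)chroman-3-yl]-2-(2-methylbut-3-en-2-yl)phenol | C=CC(C)(C)c1cc([C@@H]2COc3cc(OCOC)ccc3C2)c(OCOC)cc1O | intermediate
18 | (3R)-7-(methoxymethoxy)-3-[2-(methoxymethoxy)-5-(2-methylbut-3-en-2-yl)-4-(3-methylbut-2-enyloxy)phenyl]chroman | C=CC(C)(C)c1cc([C@@H]2COc3cc(OCOC)ccc3C2)c(OCOC)cc1OCC=C(C)C | intermediate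
19 | 7,2'-bis(trimethylsilyl) ether of manuifolin D (not isolated) | C=CC(C)(C)c1cc([C@@H]2COc3cc(O[Si](C)(C)C)ccc3C2)c(O[Si](C)(C)C)cc1OCC=C(C)C | intermediate
20 | manuifolin D, (3R)-3-[2-hydroxy-5-(2-methylbut-3-en-2-yl)-4-(3-methylbut-2-enyloxy)phenyl]chroman-7-ol | C=CC(C)(C)c1cc([C@@H]2COc3cc(O)ccc3C2)c(O)cc1OCC=C(C)C | target

Total step count: 12. Longest linear sequence: 11 steps (steps 2–12, from 3).

**Steps most likely to fail**

**Step 6 (with the preparation and handling of 8 that feeds it).**
- The carbene may be lost through azine formation with unreacted diazirine.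
- It may also be lost through insertion into the neighbouring OCH2O group.
- A MOM group may be stripped by chloride at the pyrylium stage.
- Hydride may be delivered to C4 instead of C2.

The fallback sets out from 2, comes back at 12, uses known chemistry, keeps the furan-to-pyran ring expansion and makes steps 2–5 unnecessary.
- Dichlorocarbene (CHCl3, 50% NaOH, BnEt3NCl) would be added to 2 to give 1,1-dichloro-4-(methoxymethoxy)-1a,6b-dihydro-1H-cyclopropa[b]benzofuran F1.
- Warming in ethanol with K2CO3 would open it to 3-chloro-2-ethoxy-7-(methoxymethoxy)-2H-chromene F2.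
- Ionic reduction (Et3SiH, BF3·OEt2, CH2Cl2, −78 °C) would give 3-chloro-7-(methoxymethoxy)-2H-chromene F3.
- Ring B would come from commercial 4-bromoresorcinol. Benzylation of the less hindered hydroxyl gives 5-(benzyloxy)-2-bromophenol F4.
- MOM protection gives 4-(benzyloxy)-1-bromo-2-(methoxymethoxy)benzene F5.
- Bromine–lithium exchange with n-BuLi, B(OiPr)3 and hydrolysis give [4-(benzyloxy)-2-(methoxymethoxy)phenyl]boronic acid F6.
- Suzuki–Miyaura coupling of F3 with F6 (Pd(OAc)2, SPhos, K3PO4, toluene/H2O) would give 12.

**Step 10.**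
- The allyl group may migrate toward C3'.
- The prenyl group may be lost thermally.
- The product may rearrange further (abnormal Claisen) or cyclise on long heating.

The fallback sets out from 14 and comes back at 17.
- Bromination of the phenol ring ortho to OH and para to the 2'-OMOM group (NBS, CH2Cl2/MeCN, −40 to 0 °C) would give 2-bromo-5-(methoxymethoxy)-4-[(3R)-7-(methoxymethoxy)chroman-3-yl]phenol F7.
- A palladium-catalysed, ligand-controlled γ-selective allyl–aryl coupling with prenylboronic acid pinacol ester (bulky biarylphosphine, K3PO4, aqueous THF) would install the 1,1-dimethylallyl group at C5' and give 17.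

**Step 7.**
- Facial selectivity may be poor, or turnover slow, because the ortho-substituted ring B is twisted out of the plane of the olefin.

The fallback sets out from 12 and comes back at 14.
- Hydroboration–oxidation (BH3·THF, then H2O2/NaOH) would give racemic trans-3-[4-(benzyloxy)-2-(methoxymethoxy)phenyl]-7-(methoxymethoxy)chroman-4-ol F8.
- Dess–Martin oxidation would give the configurationally labile 3-[4-(benzyloxy)-2-(methoxymethoxy)phenyl]-7-(methoxymethoxy)chroman-4-one F9.
- Noyori-type asymmetric transfer hydrogenation with dynamic kinetic resolution (RuCl[(R,R)-TsDPEN](p-cymene), HCO2H/Et3N) would give (3R,4R)-3-[4-(benzyloxy)-2-(methoxymethoxy)phenyl]-7-(methoxymethoxy)chroman-4-ol F10.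
- Hydrogenolysis (H2, Pd/C, EtOH/AcOH) would remove the benzylic 4-OH and the benzyl ether together and give 14.

Further compounds
F1 | step 6 | 1,1-dichloro-4-(methoxymethoxy)-1a,6b-dihydro-1H-cyclopropa[b]benzofuran (racemic) | COCOc1ccc2c(c1)OC1C2C1(Cl)Cl
F2 | step 6 | 3-chloro-2-ethoxy-7-(methoxymethoxy)-2H-chromene (racemic) | CCOC1Oc2cc(OCOC)ccc2C=C1Cl
F3 | step 6 | 3-chloro-7-(methoxymethoxy)-2H-chromene | COCOc1ccc2c(c1)OCC(Cl)=C2
F4 | step 6 | 5-(benzyloxy)-2-bromophenol | Oc1cc(OCc2ccccc2)ccc1Br
F5 | step 6 | 4-(benzyloxy)-1-bromo-2-(methoxymethoxy)benzene | COCOc1cc(OCc2ccccc2)ccc1Br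
F6 | step 6 | [4-(benzyloxy)-2-(methoxymethoxy)phenyl]boronic acid | COCOc1cc(OCc2ccccc2)ccc1B(O)O
F7 | step 10 | 2-bromo-5-(methoxymethoxy)-4-[(3R)-7-(methoxymethoxy)chroman-3-yl]phenol | COCOc1cc(O)c(Br)cc1[C@@H]1COc2cc(OCOC)ccc2C1
F8 | step 7 | trans-3-[4-(benzyloxy)-2-(methoxymethoxy)phenyl]-7-(methoxymethoxy)chroman-4-ol (racemic, one enantiomer drawn) | COCOc1cc(OCc2ccccc2)ccc1[C@@H]1COc2cc(OCOC)ccc2[C@H]1O
F9 | step 7 | 3-[4-(benzyloxy)-2-(methoxymethoxy)phenyl]-7-(methoxymethoxy)chroman-4-one (racemic) | COCOc1cc(OCc2ccccc2)ccc1C1COc2cc(OCOC)ccc2C1=O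
F10 | step 7 | (3R,4R)-3-[4-(benzyloxy)-2-(methoxymethoxy)phenyl]-7-(methoxymethoxy)chroman-4-ol | COCOc1cc(OCc2ccccc2)ccc1[C@@H]1COc2cc(OCOC)ccc2[C@@H]1O
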